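**Retrosynthetic overview**
1. Ring B (C1, O2, C3, C4, C4a, C8a) is the lactol of a keto acid. Removing O2 and joining C1 to C3 turns it into the α-ketol of an indan-1-one. Ring B is therefore made last, by periodate cleavage of this temporary C1–C3 bond and spontaneous lactol closure, with C3 following C4 thermodynamically.
2. The CH2–O bond of the ester is cut next. The carboxylate of fragment B (2,4-bis(benzyloxy)-3,5,6-trimethylbenzoic acid, from atraric acid) opens a spiro-epoxide, which is built on the indanone by methylenation and epoxidation.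
3. Key disconnection C4a–C4: the temporary five-membered ring is closed and C4 is set by rhodium-catalysed asymmetric isomerisation of a racemic aryl propargyl alcohol (aryl aldehyde plus propynyl Grignard reagent).
4. Enabling feature: on ring A, C8a carries C1, and of its two ortho positions C8 is blocked by oxygen, so C4a holds the only C–H. Once C1 and C3 are bonded, C4 is the β-carbon of a C1 enone. A 1,4 rhodium shift followed by 1,4-addition can then make only this bond.
5. Order of rings: ring A is bought; cyclopentanone (step 4); oxirane (step 6, opened in step 11); ring B (step 12, with loss of the cyclopentanone).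

Key step: step 4

Assumption: a first run shows which enantiomer of SEGPHOS gives the 3R ketone in step 4, and the route is written for that enantiomer.

Step 1
Reactants: 1 2,4-dimethoxy-5-methylbenzaldehyde
Product: 2 2-hydroxy-4-methoxy-5-methylbenzaldehyde
Conditions: BCl3 (1.2 equiv), CH2Cl2, −78 °C to 0 °C; aq work-up
Reagents that add atoms: none
Why: BCl3 binds in a six-membered chelate between the formyl oxygen and the ortho methoxy oxygen, so this chelation-controlled Lewis-acid cleavage of an aryl methyl ether should remove only the methyl group on the future C8 oxygen and keep the para methoxy group (future C6–OMe).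

Step 2
Reactants: 2 2-hydroxy-4-methoxy-5-methylbenzaldehyde
Product: 3 2-(benzyloxy)-4-methoxy-5-methylbenzaldehyde
Conditions: BnBr, K2CO3, DMF, 50 °C
Reagents that add atoms: benzyl bromide BrCc1ccccc1
Why: Williamson ether synthesis on the only phenol gives a benzyl ether that should survive organometallics, base, peroxide and periodate and that leaves in the final hydrogenolysis together with the benzyl groups of fragment B.

Step 3
Reactants: 3 2-(benzyloxy)-4-methoxy-5-methylbenzaldehyde; 4 1-propynylmagnesium bromide
Product: 5 racemic 1-[2-(benzyloxy)-4-methoxy-5-methylphenyl]but-2-yn-1-ol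
Conditions: THF, 0 °C to rt; aq NH4Cl
Reagents that add atoms: none
Why: 1,2-addition of an alkynyl Grignard reagent to a non-enolisable aromatic aldehyde is reliable, and the racemic carbinol centre needs no control because step 4 erases it.

Step 4
Reactants: 5 racemic 1-[2-(benzyloxy)-4-methoxy-5-methylphenyl]but-2-yn-1-ol
Product: 7 (3R)-7-(benzyloxy)-5-methoxy-3,4-dimethyl-2,3-dihydro-1H-inden-1-one, via ynone 6 (not isolated)
Conditions: [Rh(OH)(cod)]2 (2.5 mol %), SEGPHOS (5.5 mol %, whichever enantiomer leads to the 3R ketone), toluene, 60 °C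
Reagents that add atoms: none
Why: Mechanism: the monovalent rhodium alkoxide of 5 undergoes β-hydride elimination to ynone 6 held on Rh–H, syn hydrorhodation places rhodium on the α-carbon (future C3) and hydrogen on the β-carbon (future C4), a 1,4 rhodium shift exchanges the metal with the C4a hydrogen, the C4a–Rh bond adds across the enone at C4, and the oxa-π-allyl rhodium is protonated by the next molecule of 5, which restarts the cycle. The closest known reaction type is the rhodium/chiral bisphosphine-catalysed isomerisation of racemic α-arylpropargyl alcohols to β-chiral indan-1-ones, here applied to a more substituted aryl group. The one ring closed, the cyclopentanone, forms by a formal 5-endo-trig intramolecular 1,4-carborhodation, that is, migratory insertion of the C3=C4 double bond into the C4a–Rh bond. The one new stereocentre, C4 (C3 of the indanone, R), is controlled by the ligand, which selects the enone face in this insertion, and both enantiomers of 5 converge because their carbinol centre is erased at the stage of 6. The step needs site selectivity in the C–H cleavage and a shift that is faster than protonolysis of the alkenylrhodium: the first is secured by ring A itself, since of the two positions ortho to C8a one bears the benzyloxy group and only C4a bears hydrogen, the second by the aprotic medium in which the substrate alcohol is the only proton source. In one reagent-free operation the most crowded C–C bond, the only independent stereocentre and the C1 carbonyl level are obtained from an acyclic racemate, and the new centre is β to the ketone and so cannot epimerise before ring B is made.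

Step 5
Reactants: 7 (3R)-7-(benzyloxy)-5-methoxy-3,4-dimethyl-2,3-dihydro-1H-inden-1-one
Product: 8 (3S)-7-(benzyloxy)-5-methoxy-3,4-dimethyl-2-methylidene-2,3-dihydro-1H-inden-1-one (same spatial arrangement at C3; the descriptor changes by priority only)
Conditions: (CH2O)n, i-Pr2NH·CF3CO2H, CF3CO2H (10 mol %), THF, reflux
Reagents that add atoms: formaldehyde (as paraformaldehyde) C=O
Why: Mannich-type α-methylenation (formaldehyde, secondary ammonium salt, β-elimination) can occur only at C2, the sole enolisable position, the stereocentre is safe because its hydrogen sits on a carbon bound to the α-carbon of the new enone and is not vinylogously acidified, and 8 is carried on without storage to avoid dimerisation.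

Step 6
Reactants: 8 (3S)-7-(benzyloxy)-5-methoxy-3,4-dimethyl-2-methylidene-2,3-dihydro-1H-inden-1-one
Product: 9 (2S,3S)-7-(benzyloxy)-5-methoxy-3,4-dimethylspiro[indene-2,2'-oxiran]-1(3H)-one (oxirane oxygen trans to the 3-methyl group)
Conditions: 30% aq H2O2, NaOH (20 mol %), MeOH/THF, 0 °C
Reagents that add atoms: hydrogen peroxide OO
Why: In this Weitz–Scheffer nucleophilic epoxidation hydroperoxide adds to the unhindered exocyclic CH2 and the enolate closes onto oxygen on the ring face opposite to the 3-methyl group, which sets C2 as drawn, a centre that is erased again in step 12 so that its epimer would converge on the same product.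

Step 7
Reactants: 10 methyl 2,4-dihydroxy-3,6-dimethylbenzoate (atraric acid)
Product: 11 methyl 5-formyl-2,4-dihydroxy-3,6-dimethylbenzoate
Conditions: Cl2CHOMe, TiCl4, CH2Cl2, −10 °C to rt; then H2O
Reagents that add atoms: dichloromethyl methyl ether COC(Cl)Cl; water O
Why: Rieche formylation (electrophilic aromatic substitution) finds only one free ring position, C5, which is ortho to one phenol and para to the other and therefore strongly activated.

Step 8
Reactants: 11 methyl 5-formyl-2,4-dihydroxy-3,6-dimethylbenzoate
Product: 12 methyl 2,4-dihydroxy-3,5,6-trimethylbenzoate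
Conditions: Et3SiH, CF3CO2H, CH2Cl2, 0 °C to rt
Reagents that add atoms: none
Why: In this ionic hydrogenation the protonated hydroxybenzaldehyde and then the derived benzylic cation (a protonated quinone methide) each accept hydride from Et3SiH, which takes the formyl group down to methyl without touching the ester.

Step 9
Reactants: 12 methyl 2,4-dihydroxy-3,5,6-trimethylbenzoate
Product: 13 methyl 2,4-bis(benzyloxy)-3,5,6-trimethylbenzoate
Conditions: BnBr, K2CO3, DMF, 70 °C
Reagents that add atoms: benzyl bromide BrCc1ccccc1
Why: Double Williamson ether synthesis should go to completion on warming, which is needed because both phenols are flanked by two ortho substituents and one is hydrogen-bonded to the ester.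

Step 10
Reactants: 13 methyl 2,4-bis(benzyloxy)-3,5,6-trimethylbenzoate
Product: 14 2,4-bis(benzyloxy)-3,5,6-trimethylbenzoic acid
Conditions: KOH, DMSO/H2O, 100 °C; then aq HCl
Reagents that add atoms: potassium hydroxide [K+].[OH-]
Why: Saponification by acyl–oxygen cleavage of a di-ortho-substituted benzoate is slow in protic media but should proceed with poorly solvated hydroxide in hot aqueous DMSO, conditions under which aryl benzyl ethers are inert.

Step 11
Reactants: 9 (2S,3S)-7-(benzyloxy)-5-methoxy-3,4-dimethylspiro[indene-2,2'-oxiran]-1(3H)-one; 14 2,4-bis(benzyloxy)-3,5,6-trimethylbenzoic acid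
Product: 15 [(2S,3S)-7-(benzyloxy)-2-hydroxy-5-methoxy-3,4-dimethyl-1-oxo-2,3-dihydro-1H-inden-2-yl]methyl 2,4-bis(benzyloxy)-3,5,6-trimethylbenzoate
Conditions: Cs2CO3 (15 mol %), DMF, 70 °C
Reagents that add atoms: none
Why: SN2 opening of a terminal 2,2-disubstituted epoxide by a carboxylate at its CH2 group joins the two fragments through the alkyl–oxygen bond, so the crowded acyl carbon of 14 is never attacked, and C2 keeps its configuration because its C–O bond is not broken.

Step 12
Reactants: 15 [(2S,3S)-7-(benzyloxy)-2-hydroxy-5-methoxy-3,4-dimethyl-1-oxo-2,3-dihydro-1H-inden-2-yl]methyl 2,4-bis(benzyloxy)-3,5,6-trimethylbenzoate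
Product: 17 [(3R,4S)-8-(benzyloxy)-3-hydroxy-6-methoxy-4,5-dimethyl-1-oxo-3,4-dihydro-1H-isochromen-3-yl]methyl 2,4-bis(benzyloxy)-3,5,6-trimethylbenzoate, via keto acid 16 (not isolated)
Conditions: H5IO6, THF/H2O, 0 °C to rt
Reagents that add atoms: orthoperiodic acid O=I(O)(O)(O)(O)O
Why: Malaprade-type periodate cleavage of the α-ketol breaks the temporary C1–C2 bond of the indanone to give the acid and the ketone, which close at once to the six-membered lactol, and because this ring–chain tautomerism is reversible C3 settles under thermodynamic control by C4, with the 4-methyl group pseudoaxial to avoid the C5 methyl group, the 3-hydroxyl group axial (anomeric effect) and trans to it, and the acyloxymethyl group equatorial, which is the 3R configuration.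

Step 13
Reactants: 17 [(3R,4S)-8-(benzyloxy)-3-hydroxy-6-methoxy-4,5-dimethyl-1-oxo-3,4-dihydro-1H-isochromen-3-yl]methyl 2,4-bis(benzyloxy)-3,5,6-trimethylbenzoate
Product: 18 [(3R,4S)-3,8-dihydroxy-6-methoxy-4,5-dimethyl-1-oxo-3,4-dihydro-1H-isochromen-3-yl]methyl 2,4-dihydroxy-3,5,6-trimethylbenzoate (CNP0157156.2)
Conditions: H2 (1 atm), Pd/C, EtOAc, rt
Reagents that add atoms: none
Why: Hydrogenolysis of the three aryl benzyl ethers over palladium is neutral, so the ester, the lactol and the C4 centre (which could epimerise through the open keto acid under base) should be left alone, and C3 stays at the same thermodynamic 3R lactol, now reinforced by the hydrogen bond from the C8 hydroxyl group to the C1 carbonyl group.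

**Compound list**
1 | 2,4-dimethoxy-5-methylbenzaldehyde | COc1cc(OC)c(C=O)cc1C | starting material
2 | 2-hydroxy-4-methoxy-5-methylbenzaldehyde | COc1cc(O)c(C=O)cc1C | intermediate
3 | 2-(benzyloxy)-4-methoxy-5-methylbenzaldehyde | COc1cc(OCc2ccccc2)c(C=O)cc1C | intermediate
4 | 1-propynylmagnesium bromide | CC#C[Mg]Br | starting material
5 | racemic 1-[2-(benzyloxy)-4-methoxy-5-methylphenyl]but-2-yn-1-ol | COc1cc(OCc2ccccc2)c(C(O)C#CC)cc1C | intermediate
6 | 1-[2-(benzyloxy)-4-methoxy-5-methylphenyl]but-2-yn-1-one (ynone, not isolated) | COc1cc(OCc2ccccc2)c(C(=O)C#CC)cc1C | intermediate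
7 | (3R)-7-(benzyloxy)-5-methoxy-3,4-dimethyl-2,3-dihydro-1H-inden-1-one | COc1cc(OCc3ccccc3)c2c(c1C)[C@H](C)CC2=O | intermediate
8 | (3S)-7-(benzyloxy)-5-methoxy-3,4-dimethyl-2-methylidene-2,3-dihydro-1H-inden-1-one | COc1cc(OCc3ccccc3)c2c(c1C)[C@H](C)C(=C)C2=O | intermediate
9 | (2S,3S)-7-(benzyloxy)-5-methoxy-3,4-dimethylspiro[indene-2,2'-oxiran]-1(3H)-one | COc1cc(OCc3ccccc3)c2c(c1C)[C@H](C)[C@]4(CO4)C2=O | intermediate
10 | methyl 2,4-dihydroxy-3,6-dimethylbenzoate (atraric acid) | COC(=O)c1c(C)cc(O)c(C)c1O | starting material
11 | methyl 5-formyl-2,4-dihydroxy-3,6-dimethylbenzoate | COC(=O)c1c(C)c(C=O)c(O)c(C)c1O | intermediate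
12 | methyl 2,4-dihydroxy-3,5,6-trimethylbenzoate | COC(=O)c1c(C)c(C)c(O)c(C)c1O | intermediate
13 | methyl 2,4-bis(benzyloxy)-3,5,6-trimethylbenzoate | COC(=O)c1c(C)c(C)c(OCc2ccccc2)c(C)c1OCc1ccccc1 | intermediate
14 | 2,4-bis(benzyloxy)-3,5,6-trimethylbenzoic acid | OC(=O)c1c(C)c(C)c(OCc2ccccc2)c(C)c1OCc1ccccc1 | intermediate
15 | [(2S,3S)-7-(benzyloxy)-2-hydroxy-5-methoxy-3,4-dimethyl-1-oxo-2,3-dihydro-1H-inden-2-yl]methyl 2,4-bis(benzyloxy)-3,5,6-trimethylbenzoate | COc1cc(OCc3ccccc3)c2c(c1C)[C@H](C)[C@](O)(COC(=O)c1c(C)c(C)c(OCc4ccccc4)c(C)c1OCc1ccccc1)C2=O | intermediate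
16 | 2-(benzyloxy)-6-[(2S)-4-{[2,4-bis(benzyloxy)-3,5,6-trimethylbenzoyl]oxy}-3-oxobutan-2-yl]-4-methoxy-5-methylbenzoic acid (keto acid, not isolated) | COc1cc(OCc3ccccc3)c(C(=O)O)c(c1C)[C@H](C)C(=O)COC(=O)c1c(C)c(C)c(OCc4ccccc4)c(C)c1OCc1ccccc1 | intermediate
17 | [(3R,4S)-8-(benzyloxy)-3-hydroxy-6-methoxy-4,5-dimethyl-1-oxo-3,4-dihydro-1H-isochromen-3-yl]methyl 2,4-bis(benzyloxy)-3,5,6-trimethylbenzoate | COc1cc(OCc3ccccc3)c2c(c1C)[C@H](C)[C@](O)(COC(=O)c1c(C)c(C)c(OCc4ccccc4)c(C)c1OCc1ccccc1)OC2=O | intermediate
18 | [(3R,4S)-3,8-dihydroxy-6-methoxy-4,5-dimethyl-1-oxo-3,4-dihydro-1H-isochromen-3-yl]methyl 2,4-dihydroxy-3,5,6-trimethylbenzoate | COc1cc(O)c2c(c1C)[C@H](C)[C@](O)(COC(=O)c1c(C)c(C)c(O)c(C)c1O)OC2=O | target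

Total step count: 13. Longest linear sequence: 9 (steps 1 to 6, then 11 to 13).

**Steps most likely to fail**

Step 4. The alkenylrhodium may be protonated before the 1,4 shift reaches the crowded C4a–H next to the C5 methyl group, which would stop the cascade at the open-chain enone. The small methyl group may also give weak facial discrimination in the insertion. The fallback separates bond formation from stereo-induction.
- It sets out from 3, which is annulated oxidatively with 1-(trimethylsilyl)propyne ([Cp*RhCl2]2, AgSbF6, acetohydrazide as transient directing group, Ag2CO3, dioxane, heat).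
- C–H activation at C4a, alkyne insertion with silicon next to the metal and ring closure onto the C=N bond should give 7-(benzyloxy)-5-methoxy-3,4-dimethyl-2-(trimethylsilyl)-1H-inden-1-one F1.
- Protodesilylation (TBAF, wet THF) gives 7-(benzyloxy)-5-methoxy-3,4-dimethyl-1H-inden-1-one F2.
- Asymmetric copper hydride conjugate reduction (Cu(OAc)2, DTBM-SEGPHOS of the handedness appropriate for (3R)-7, PMHS, t-BuOH, toluene) sets the methyl-bearing centre and comes back to the route at 7.

Step 12. Hydration of the electron-rich, ortho-substituted aryl ketone may be too reluctant for the cyclic periodate ester to form. A long exposure to acid could then let C4 epimerise through the enol of the open keto acid, and because C3 follows C4 this would appear as loss of enantiomeric purity. The fallback replaces the ketol cleavage by a glycol cleavage.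
- It sets out from 15, which is reduced (NaBH4, MeOH/THF, 0 °C) to [(2S,3S)-7-(benzyloxy)-1,2-dihydroxy-5-methoxy-3,4-dimethyl-2,3-dihydro-1H-inden-2-yl]methyl 2,4-bis(benzyloxy)-3,5,6-trimethylbenzoate F5 (C1 epimers, both usable).
- Criegee cleavage (Pb(OAc)4, CH2Cl2, 0 °C) gives (3S)-3-[3-(benzyloxy)-2-formyl-5-methoxy-6-methylphenyl]-2-oxobutyl 2,4-bis(benzyloxy)-3,5,6-trimethylbenzoate F6.
- Pinnick oxidation (NaClO2, NaH2PO4, 2-methyl-2-butene, t-BuOH/H2O) gives 16, which closes and comes back to the route at 17.

Step 11. SN2 attack at the methylene group next to the spiro quaternary carbon may be slow, so that thermal or base-induced decay of the epoxy ketone competes. The fallback forms the acyl–oxygen bond instead of the alkyl–oxygen bond and also bypasses step 6.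
- It sets out from 8, which is dihydroxylated (OsO4 cat., NMO, acetone/H2O) from the face opposite to the 3-methyl group to (2S,3S)-7-(benzyloxy)-2-hydroxy-2-(hydroxymethyl)-5-methoxy-3,4-dimethyl-2,3-dihydro-1H-inden-1-one F3.
- Acid 14 is activated with trifluoroacetic anhydride in toluene as 2,4-bis(benzyloxy)-3,5,6-trimethylbenzoic trifluoroacetic anhydride F4. This acylium-type activation suits hindered, electron-rich benzoic acids.
- F4 acylates the primary hydroxyl group of F3 selectively, which comes back to the route at 15.

**Further compounds**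
F1 | step 4 | 7-(benzyloxy)-5-methoxy-3,4-dimethyl-2-(trimethylsilyl)-1H-inden-1-one | COc1cc(OCc3ccccc3)c2c(c1C)C(C)=C([Si](C)(C)C)C2=O
F2 | step 4 | 7-(benzyloxy)-5-methoxy-3,4-dimethyl-1H-inden-1-one | COc1cc(OCc3ccccc3)c2c(c1C)C(C)=CC2=O
F3 | step 11 | (2S,3S)-7-(benzyloxy)-2-hydroxy-2-(hydroxymethyl)-5-methoxy-3,4-dimethyl-2,3-dihydro-1H-inden-1-one | COc1cc(OCc3ccccc3)c2c(c1C)[C@H](C)[C@](O)(CO)C2=O
F4 | step 11 | 2,4-bis(benzyloxy)-3,5,6-trimethylbenzoic trifluoroacetic anhydride | O=C(OC(=O)C(F)(F)F)c1c(C)c(C)c(OCc2ccccc2)c(C)c1OCc1ccccc1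
F5 | step 12 | [(2S,3S)-7-(benzyloxy)-1,2-dihydroxy-5-methoxy-3,4-dimethyl-2,3-dihydro-1H-inden-2-yl]methyl 2,4-bis(benzyloxy)-3,5,6-trimethylbenzoate (C1 epimers) | COc1cc(OCc3ccccc3)c2c(c1C)[C@H](C)[C@](O)(COC(=O)c1c(C)c(C)c(OCc4ccccc4)c(C)c1OCc1ccccc1)C2O
F6 | step 12 | (3S)-3-[3-(benzyloxy)-2-formyl-5-methoxy-6-methylphenyl]-2-oxobutyl 2,4-bis(benzyloxy)-3,5,6-trimethylbenzoate | COc1cc(OCc3ccccc3)c(C=O)c(c1C)[C@H](C)C(=O)COC(=O)c1c(C)c(C)c(OCc4ccccc4)c(C)c1OCc1ccccc1
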